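**Assumption:** the target, methyl 2-(5-hexadecylfuran-2-yl)acetate (C23H40O3), has no stereocentres or stereogenic double bonds, so it is achiral and no enantiocontrol is needed. The route has not been run; Step 2 is a proposed one-pot method assembled from two known reaction types.

## Retrosynthetic overview

1. Avoided: alkylating or acylating a pre-formed furan (2-furyllithium + C16H33Br, or Friedel–Crafts on methyl 2-furylacetate). The furan is instead built de novo, last, from two acyclic pieces.
2. Acyl piece: heptadecanoyl chloride (1) + TMS-diazomethane (2) ⇒ 1-diazooctadecan-2-one (3). Ester piece: methyl but-3-ynoate (4).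
3. Key disconnection, furan C3–C4 bond: Cu-carbene/acetylide coupling of 3 with 4 gives the skipped ynone methyl 6-oxodocos-3-ynoate (5).
4. Furan O–C2 bond: in-pot 5-endo cycloisomerisation of 5 gives the target (6). The furan is the only ring and forms in the final operation.

## Route

**Step 1**
Reactants: 1, heptadecanoyl chloride (C16H33COCl); 2, (trimethylsilyl)diazomethane
Product: 3, 1-diazooctadecan-2-one (C16H33–CO–CH=N2)
Conditions: TMSCHN2 (2.0 equiv, 2 M in hexanes), THF/MeCN 1:1, 0 °C → rt, 5 h; NaHCO3 work-up; protect from light and acid
Reagents that add atoms: (trimethylsilyl)diazomethane, C[Si](C)(C)C=[N+]=[N-]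
Why: Acylation of a diazomethane surrogate (Arndt–Eistert-type diazoketone synthesis, Aoyama–Shioiri variant) is reliable for unhindered aliphatic acid chlorides; compound 2 delivers the CHN2 carbon and both nitrogens, its silyl group is cleaved in situ and on the bicarbonate work-up, and the product has no other functional group and no stereocentre.

**Step 2**
Reactants: 3, 1-diazooctadecan-2-one; 4, methyl but-3-ynoate (HC≡C–CH2–CO2Me, 1.5 equiv)
Product: 6, methyl 2-(5-hexadecylfuran-2-yl)acetate (target), via 5, methyl 6-oxodocos-3-ynoate (MeO2C–CH2–C≡C–CH2–CO–C16H33, not isolated)
Conditions: CuI (10 mol %), MeCN/THF 2:1, rt, 3 added by syringe pump over 4 h (no base present); once N2 evolution stops and the diazo IR band is gone, add Et3N (3 equiv), 70 °C, 6 h, same pot; neutral work-up, chromatography on Et3N-deactivated silica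
Reagents that add atoms: none
Why: Proposed new method: the Cu(I) acetylide of 4 traps 3 as a copper carbene, alkynyl migratory insertion and protodemetalation give skipped ynone 5 (closest known type: base-free CuI-catalysed coupling of terminal alkynes with diazoacetates to 3-alkynoates), then Et3N equilibrates 5 with its allenyl-ketone/allenoate tautomers and the ketone oxygen closes 5-endo onto the alkyne carbon bearing CH2CO2Me, aromatising to the 2,5-disubstituted furan (closest known type: CuI/Et3N or Ag(I) Marshall-type cycloisomerisation of alkynyl/allenyl ketones to furans); both tautomer manifolds converge on the same furan, every product atom comes from 3 and 4 with loss of N2, and no stereocentre is formed.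

Atom map for Step 2: furan O and C5 (bearing C16H33) are the ketone C=O of 3; C4 is the diazo carbon; C3 is the terminal alkyne carbon of 4; C2 is the internal alkyne carbon, which keeps its CH2CO2Me. C18H34N2O + C5H6O2 − N2 = C23H40O3.

## Compound list

1 | heptadecanoyl chloride | CCCCCCCCCCCCCCCCC(=O)Cl | starting material
2 | (trimethylsilyl)diazomethane | C[Si](C)(C)C=[N+]=[N-] | starting material
3 | 1-diazooctadecan-2-one | CCCCCCCCCCCCCCCCC(=O)C=[N+]=[N-] | intermediate
4 | methyl but-3-ynoate | C#CCC(=O)OC | starting material
5 | methyl 6-oxodocos-3-ynoate | CCCCCCCCCCCCCCCCC(=O)CC#CCC(=O)OC | intermediate (transient, not isolated)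
6 | methyl 2-(5-hexadecylfuran-2-yl)acetate | CCCCCCCCCCCCCCCCc1ccc(CC(=O)OC)o1 | target

## Summary

Total step count: 2. Longest linear sequence: 2.

The route has only two steps, so the three failure points are the two stages of Step 2 and Step 1.

1. **Step 2, coupling stage.** Risks: carbene dimerisation of 3 to the ene-dione, slow base-free acetylide formation, premature isomerisation of 4 to the allenoate followed by dipolar cycloaddition with 3. Fallback: drop the carbene coupling for a Paal–Knorr route. Methyl acetoacetate dianion (NaH, n-BuLi) opens 1,2-epoxyoctadecane (BF3·OEt2) to methyl 6-hydroxy-3-oxodocosanoate; DMP oxidation gives the 3,6-dioxo ester; p-TsOH in PhMe closes the furan.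
2. **Step 2, cycloisomerisation stage.** Risk: the doubly activated skipped ynone drains to the conjugated 6-oxo-2,4-dienoate instead of cyclising. Fallback: avoid the skipped 3-ynone altogether by γ-propargylating methyl acetoacetate dianion with 1-bromooctadec-2-yne (from propargyl alcohol + 1-bromopentadecane, then PBr3). The resulting methyl 3-oxodocos-6-ynoate cyclises 5-exo-dig and aromatises (Au(I) or PdCl2(MeCN)2) to the same furan.
3. **Step 1.** Risks: α-chloroketone by-product, or loss of 3 on acidic silica. Fallback: make 3 by detrifluoroacetylative diazo transfer on commercial 2-octadecanone (LiHMDS, CF3CO2CH2CF3; then MsN3, Et3N) instead of acylating a diazoalkane.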